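Bet on noon, and judge each flask by one number: how much Z must convert before G can start.

| flask | Z | D | X | temperature | remark | time |
|---|---|---|---|---|---|---|
| Friday's | 10 mM | 14 mM | 19 mM | 20 °C | run made earlier |  |
| Tuesday's | 40 mM | 14 mM | 19 mM | 40 °C | run made earlier |  |
| Monday's | 20 mM | 28 mM | 19 mM | 20 °C | run made earlier |  |
| noon | 20 mM | 14.0 mM | 19.0 mM | 55 °C |  | 15 h |
| winter | 20 mM | 14.0 mM | 19.0 mM | 40 °C |  | 15 h |
| dusk | 20 mM | 14.0 mM | 19.0 mM | 25 °C |  | 15 h |

| run | time / h | G / % |
|---|---|---|
| Friday's | 8.00 | 1.2 |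
| Friday's | 12.0 | 0 |
| Friday's | 15.0 | 0 |
| Friday's | 25.0 | 0.8 |
| Friday's | 30.0 | 0 |
| Friday's | 60.0 | 0 |
| Friday's | 96.0 | 0 |
| Tuesday's | 3.00 | 0 |
| Tuesday's | 4.00 | 0 |
| Tuesday's | 6.00 | 0 |
| Tuesday's | 8.00 | 0.2 |
| Tuesday's | 12.0 | 8.4 |
| Tuesday's | 20.0 | 18.2 |
| Tuesday's | 30.0 | 21.6 |
| Monday's | 15.0 | 0.2 |
| Monday's | 30.0 | 0.2 |
| Monday's | 60.0 | 0.9 |
| Monday's | 72.0 | 1.4 |
| Monday's | 96.0 | 0.6 |

(standard deviation of a reading: 1 percentage point)

1. which flask leads in amount of G, in percent of the Z charged ("all alike" within 1.5 percentage points) (noon / winter / dusk / all alike)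
2. how much G is there at the end, in percent of the Z charged: noon
3. how much G is there at the end, in percent of the Z charged: winter
4. how much G is there at the end, in percent of the Z charged: dusk

- the earlier runs were read with a standard deviation of 1 percentage point
- on the list of suspects stand: X -> E; D + J <-> G; X + J -> Q; 2 X -> L; Z -> J

Tuesday's run shows an induction period. G reads 0.2% at 8.00 h, then 8.4% at 12.0 h. Take two suspects, Z → J and X + J → Q, and let X catch J before D can hold it. Freeze J near zero while X stands. Then G waits until the J made equals the X charged. For the new flasks that point is 95.0% of the Z, the X charge over the Z charge. Call this the break-even conversion.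

Turn the question round. For winter to show G, its Z must pass break-even within 15 h. This is my own reckoning, and it counts no other loss of X.

Rate constant read from Tuesday's lag, with 0.525 of its Z left:

k = −ln(0.525) / 8.00 h = 0.0805 /h

Rate constant needed, with 0.0500 of the Z left:

k = −ln(0.0500) / 15 h = 0.200 /h

Winter runs at Tuesday's temperature, and the constant it needs exceeds the one read by a factor of 2.48. Dusk is colder. Noon must earn that factor from its 55 °C, and I expect it does. So I commit to noon in front, with winter and dusk near zero.

The forecast also names noon. It gives noon 9% (range 1.5% to 20%), winter 0.3% and dusk 0%. On the X lost by other routes it says: “That loss is poorly known”.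

The flasks give noon 27.0%, winter 3.48% and dusk 0.0124%, so noon leads.

    X → E (k = 8.99 × 10⁻⁵ /h, Ea = 115 kJ/mol)
    D + J ⇌ G (K = 180 /M, k = 1760 /M/h, Ea = 57.0 kJ/mol, ΔH = 5.00 kJ/mol)
    X + J → Q (k = 37000 /M/h, Ea = 51.0 kJ/mol)
    2 X → L (k = 6.20 /M/h, Ea = 72.0 kJ/mol)
    Z → J (k = 0.0507 /h, Ea = 99.0 kJ/mol)
    (constants at 40 °C)

Correct break-even at noon. X pairing with itself made 3.93 mM of L, two X each, so break-even falls from 95.0% to 55.7%, and Q stands at 55.7%. Strike that pairing out and noon's G drops from 27.0% to 2.80%, so the pairing is one part of the cause of noon's G. Dusk's 0.0124% has two causes acting together: X + J → Q, without which it reads 7.11%, and the reading at 15 h, since at 150 h it reads 17.1%. Now charge the winter recipe with 50 mM of Z. The same subtraction gives 26.0%, Q stands at 25.9%, and G reaches 14.8%.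

The earlier runs and the new flask were computed with constants of no real substance, and the scatter is random.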